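**Retrosynthetic overview**

- The target is a normal-series labdane (ring A = C1–C5/C10, ring B = C5–C10). The end game starts from a C6 ketone: α-hydroxylation at C7 through the extended enolate (which also places C8=C9), isovalerate, reduction to the 6β-alcohol, acetate.
- Ring B read as C10=C5–C6(O)–C7–C8(CH3)=C9 is a 3-oxy-1,5-diene, the retron of an oxy-Cope shift for C9–C10. Its C6 carbonyl lies 1,5 to the C8 methallyl unit, the retron of a type 2 carbonyl-ene closure for C6–C7. The C6 oxygen can bridge C6 to C9.
- Key step: bis-allylic ether 9 (O6 ties C6 to C9; neither ring-B bond present) undergoes [2,3]-Wittig shift, anionic oxy-Cope shift and carbonyl-ene closure in one pot. Ring A is bought; ring B is the only ring formed.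
- Ether 9 comes from β-cyclogeranyl bromide (from β-cyclocitral) and the (R)-allylic alcohol 7 (methyl geranate, Shi epoxidation, epoxide-to-allylic-alcohol isomerisation). The C9 carbinol centre is relayed to C6 and then to quaternary C10.

Key step: step 7

Remark: labdane numbering is used throughout (C11–C16 side chain, C17 on C8, C18/C19 on C4, C20 on C10); the C15 acid is carried unprotected from step 9 on, and mixed anhydrides formed at C15 in steps 11 and 13 are hydrolysed on work-up.

Step 1
Reactants: 1 β-cyclocitral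
Product: 2 β-cyclogeraniol
Conditions: NaBH4, MeOH, 0 °C
Reagents that add atoms: none
Why: Borohydride 1,2-reduction of the hindered enal should give the primary allylic alcohol; no stereocentre is formed.

Step 2
Reactants: 2 β-cyclogeraniol
Product: 3 β-cyclogeranyl bromide
Conditions: PBr3, pyridine (cat.), Et2O, −10 °C; used crude
Reagents that add atoms: phosphorus tribromide PBr3 (BrP(Br)Br)
Why: Substitution of the primary allylic alcohol through its phosphite ester (SN2) should give the bromide without allylic transposition at low temperature.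

Step 3
Reactants: 4 methyl geranate
Product: 5 methyl (2E,6R)-6,7-epoxy-3,7-dimethyloct-2-enoate
Conditions: D-fructose-derived Shi ketone (0.3 equiv), KHSO5 (as 2KHSO5·KHSO4·K2SO4), K2CO3, Bu4NHSO4, MeCN/dimethoxymethane/aqueous buffer, 0 °C
Reagents that add atoms: potassium peroxymonosulfate KHSO5 ([K+].[O-]S(=O)(=O)OO)
Why: Shi asymmetric epoxidation: the chiral dioxirane attacks only the electron-rich trisubstituted 6,7-olefin (the conjugated 2,3-olefin is deactivated) through the spiro transition state and should set the 6R epoxide carbon.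

Step 4
Reactants: 5 methyl (2E,6R)-6,7-epoxy-3,7-dimethyloct-2-enoate
Product: 7 methyl (2E,6R)-6-hydroxy-3,7-dimethylocta-2,7-dienoate, via silyl ether 6 (not isolated)
Conditions: Me3SiOTf, 2,6-lutidine, toluene, −78 °C; DBU, rt; then K2CO3, MeOH, 0 °C
Reagents that add atoms: none
Why: Silyl-triflate-mediated epoxide-to-allylic-alcohol isomerisation: opening at the tertiary carbon and base-induced loss of a methyl proton should give the isopropenyl carbinol silyl ether with the C6–O bond untouched (retention), and methanolysis frees the alcohol.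

Step 5
Reactants: 7 methyl (2E,6R)-6-hydroxy-3,7-dimethylocta-2,7-dienoate; 3 β-cyclogeranyl bromide
Product: 8 methyl (2E,6R)-3,7-dimethyl-6-[(2,6,6-trimethylcyclohex-1-en-1-yl)methoxy]octa-2,7-dienoate
Conditions: NaH, Bu4NI (cat.), THF/DMF, 0 °C to rt
Reagents that add atoms: none
Why: Williamson ether synthesis: the secondary alkoxide should displace the primary allylic bromide (SN2) without touching the carbinol stereocentre.

Step 6
Reactants: 8 methyl (2E,6R)-3,7-dimethyl-6-[(2,6,6-trimethylcyclohex-1-en-1-yl)methoxy]octa-2,7-dienoate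
Product: 9 (2E,6R)-3,7-dimethyl-6-[(2,6,6-trimethylcyclohex-1-en-1-yl)methoxy]octa-2,7-dien-1-ol
Conditions: i-Bu2AlH (2.5 equiv), CH2Cl2, −78 °C
Reagents that add atoms: none
Why: Hydride reduction of the conjugated ester to the allylic alcohol frees the C15 hydroxyl, which as its alkoxide is inert in the strongly basic key step; no stereocentre changes.

Step 7
Reactants: 9 (2E,6R)-3,7-dimethyl-6-[(2,6,6-trimethylcyclohex-1-en-1-yl)methoxy]octa-2,7-dien-1-ol
Product: 13 labda-8(17),13E-diene-6β,15-diol, via dilithium dienediolate 10 (not isolated), via dipotassium enolate 11 (not isolated), via seco-aldehyde 12 (not isolated)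
Conditions: n-BuLi (2.2 equiv), THF, −78 to −20 °C; KOt-Bu, 18-crown-6, −20 to 40 °C; AcOH (4.5 equiv), −78 °C; solvent exchange to CH2Cl2, Me2AlCl (4 equiv), −78 to 0 °C; one pot
Reagents that add atoms: none
Why: n-BuLi removes a proton from the less substituted α-oxygenated allylic position (C6H2) and the carbanion undergoes a [2,3]-Wittig shift onto the isopropenyl CH2 (provisional C6–C7 bond, O–C9 cleaved, E-C8=C9 olefin) to give 1,5-dien-3-olate 10; its potassium salt rearranges by an anionic oxy-Cope [3,3] shift through a chair transition state (C9–C10 formed at the quaternary carbon, the provisional C6–C7 bond broken) to enolate 11, and after protonation aldehyde 12 closes by a Me2AlCl-promoted type 2 carbonyl-ene reaction in which the isopropenyl CH2 adds to C6=O and a methyl hydrogen is transferred (final C6–C7 bond, exocyclic 8(17)-olefin). The closest known reactions are the tandem [2,3]-Wittig/anionic oxy-Cope rearrangement of bis-allylic ethers and the type 2 ene cyclisation of 5-methylhex-5-enals to 3-methylenecyclohexanols. Ring B closes in the ene step through a six-membered chair, the tether sitting on the central carbon of the ene unit. The (R)-ether carbon C9 should transfer its chirality suprafacially to the C6 carbinol (6S) in the Wittig step; the chair oxy-Cope with equatorial alkoxide (the axial alternative clashes with the axial C10 methyl) then sets C10 and C9; C5 is set by protonation and equilibration of the aldehyde to the equatorial formyl group cis to the C10 methyl (trans fusion); the C6 carbinol configuration is immaterial because C6 is oxidised in step 8. The step needs lithiation at C6 and not C9 (favoured by the lower substitution of C6H2) and an E-selective Wittig shift (usual for stabilised allyl carbanions; here the main uncertainty because of the C8 methyl).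

Step 8
Reactants: 13 labda-8(17),13E-diene-6β,15-diol
Product: 14 6-oxolabda-8(17),13E-dien-15-al
Conditions: Dess–Martin periodinane (2.5 equiv), NaHCO3, CH2Cl2, 0 °C to rt
Reagents that add atoms: none
Why: Dess–Martin oxidation should convert the secondary C6 alcohol into the ketone and the primary allylic C15 alcohol into the E-enal in one step, erasing the C6 configuration.

Step 9
Reactants: 14 6-oxolabda-8(17),13E-dien-15-al
Product: 15 6-oxolabda-8(17),13E-dien-15-oic acid
Conditions: NaClO2, NaH2PO4, 2-methyl-2-butene, t-BuOH/H2O, 0 °C to rt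
Reagents that add atoms: sodium chlorite NaClO2 ([Na+].[O-]Cl=O)
Why: Pinnick oxidation takes the enal to the carboxylic acid while the scavenger removes hypochlorite, so the ketone and the olefins should be untouched.

Step 10
Reactants: 15 6-oxolabda-8(17),13E-dien-15-oic acid
Product: 17 7α-hydroxy-6-oxolabda-8,13E-dien-15-oic acid, via extended enolate 16 (not isolated)
Conditions: KN(SiMe3)2 (2.1 equiv), t-BuOH (0.2 equiv), THF, −78 to 0 °C (equilibration); −78 °C, 2-(phenylsulfonyl)-3-phenyloxaziridine; AcOH, −78 °C
Reagents that add atoms: 2-(phenylsulfonyl)-3-phenyloxaziridine (O=S(=O)(c1ccccc1)N1OC1c1ccccc1)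
Why: Under equilibrating conditions the β,γ-unsaturated ketone should give the thermodynamic extended enolate with the tetrasubstituted C8=C9 bond (the axial H9 is aligned for removal and C9 loses its stereocentre), and oxaziridine α-hydroxylation of this dienolate at C7 by axial attack on the α face, away from the axial C10 methyl, should set 7α-OH.

Step 11
Reactants: 17 7α-hydroxy-6-oxolabda-8,13E-dien-15-oic acid
Product: 18 7α-(3-methylbutanoyloxy)-6-oxolabda-8,13E-dien-15-oic acid
Conditions: 3-methylbutanoic anhydride (3 equiv), DMAP (cat.), Et3N, CH2Cl2, 0 °C; aqueous NaHCO3/THF work-up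
Reagents that add atoms: 3-methylbutanoic anhydride (CC(C)CC(=O)OC(=O)CC(C)C)
Why: DMAP-catalysed acylation of the secondary allylic alcohol at low temperature should outrun enolisation of the α-ketol, leaving C7 untouched.

Step 12
Reactants: 18 7α-(3-methylbutanoyloxy)-6-oxolabda-8,13E-dien-15-oic acid
Product: 19 6β-hydroxy-7α-(3-methylbutanoyloxy)labda-8,13E-dien-15-oic acid
Conditions: NaBH4 (excess), CeCl3·7H2O, MeOH/THF, −40 °C
Reagents that add atoms: none
Why: Luche-type borohydride reduction: hydride should attack C6 from the α face because the β face is blocked by the syn-axial C4 and C10 methyl groups, giving the axial 6β alcohol, trans-diaxial to the C7 ester so that acyl migration is not possible.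

Step 13
Reactants: 19 6β-hydroxy-7α-(3-methylbutanoyloxy)labda-8,13E-dien-15-oic acid
Product: 20 6β-acetoxy-7α-(3-methylbutanoyloxy)labda-8,13E-dien-15-oic acid (target)
Conditions: Ac2O, DMAP, pyridine, 40 °C; then H2O/THF
Reagents that add atoms: acetic anhydride (CC(=O)OC(C)=O)
Why: DMAP-catalysed acetylation should esterify the hindered axial alcohol without change at any stereocentre.

**Compound list**

1 | β-cyclocitral, 2,6,6-trimethylcyclohex-1-ene-1-carbaldehyde | CC1=C(C=O)C(C)(C)CCC1 | starting material
2 | β-cyclogeraniol, (2,6,6-trimethylcyclohex-1-en-1-yl)methanol | CC1=C(CO)C(C)(C)CCC1 | intermediate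
3 | β-cyclogeranyl bromide, 2-(bromomethyl)-1,3,3-trimethylcyclohex-1-ene | CC1=C(CBr)C(C)(C)CCC1 | intermediate
4 | methyl geranate, methyl (2E)-3,7-dimethylocta-2,6-dienoate | COC(=O)/C=C(\C)CCC=C(C)C | starting material
5 | methyl (2E,6R)-6,7-epoxy-3,7-dimethyloct-2-enoate | COC(=O)/C=C(\C)CC[C@H]1OC1(C)C | intermediate
6 | methyl (2E,6R)-3,7-dimethyl-6-(trimethylsilyloxy)octa-2,7-dienoate | COC(=O)/C=C(\C)CC[C@@H](O[Si](C)(C)C)C(C)=C | intermediate (not isolated)
7 | methyl (2E,6R)-6-hydroxy-3,7-dimethylocta-2,7-dienoate | COC(=O)/C=C(\C)CC[C@@H](O)C(C)=C | intermediate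
8 | methyl (2E,6R)-3,7-dimethyl-6-[(2,6,6-trimethylcyclohex-1-en-1-yl)methoxy]octa-2,7-dienoate | COC(=O)/C=C(\C)CC[C@@H](OCC1=C(C)CCCC1(C)C)C(C)=C | intermediate
9 | (2E,6R)-3,7-dimethyl-6-[(2,6,6-trimethylcyclohex-1-en-1-yl)methoxy]octa-2,7-dien-1-ol | OC/C=C(\C)CC[C@@H](OCC1=C(C)CCCC1(C)C)C(C)=C | intermediate
10 | dilithium (2E,6E,9S)-3,7-dimethyl-9-(2,6,6-trimethylcyclohex-1-en-1-yl)nona-2,6-diene-1,9-diolate | [Li+].[Li+].[O-]C/C=C(\C)CC/C=C(\C)C[C@H]([O-])C1=C(C)CCCC1(C)C | intermediate (not isolated)
11 | dipotassium salt of the C5=C6 enolate and C15 alkoxide of aldehyde 12 | [K+].[K+].[O-]/C=C1\C(C)(C)CCC[C@]1(C)[C@@H](CC/C(C)=C/C[O-])C(C)=C | intermediate (not isolated)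
12 | (1S,2R)-2-[(3S,6E)-8-hydroxy-2,6-dimethylocta-1,6-dien-3-yl]-2,6,6-trimethylcyclohexane-1-carbaldehyde (15-hydroxy-6,7-secolabda-7,13E-dien-6-al) | O=C[C@H]1C(C)(C)CCC[C@]1(C)[C@@H](CC/C(C)=C/CO)C(C)=C | intermediate (not isolated)
13 | labda-8(17),13E-diene-6β,15-diol (5α-H, 9α-H, 10β-CH3; the 6-epimer converges in step 8) | O[C@@H]1CC(=C)[C@H](CC/C(C)=C/CO)[C@@]2(C)CCCC(C)(C)[C@H]12 | intermediate
14 | 6-oxolabda-8(17),13E-dien-15-al | O=C1CC(=C)[C@H](CC/C(C)=C/C=O)[C@@]2(C)CCCC(C)(C)[C@H]12 | intermediate
15 | 6-oxolabda-8(17),13E-dien-15-oic acid | O=C1CC(=C)[C@H](CC/C(C)=C/C(=O)O)[C@@]2(C)CCCC(C)(C)[C@H]12 | intermediate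
16 | dipotassium 6-oxidolabda-6,8,13E-trien-15-oate | [K+].[K+].[O-]C1=CC(C)=C(CC/C(C)=C/C(=O)[O-])[C@@]2(C)CCCC(C)(C)[C@H]12 | intermediate (not isolated)
17 | 7α-hydroxy-6-oxolabda-8,13E-dien-15-oic acid | O=C1[C@@H](O)C(C)=C(CC/C(C)=C/C(=O)O)[C@@]2(C)CCCC(C)(C)[C@H]12 | intermediate
18 | 7α-(3-methylbutanoyloxy)-6-oxolabda-8,13E-dien-15-oic acid | O=C1[C@@H](OC(=O)CC(C)C)C(C)=C(CC/C(C)=C/C(=O)O)[C@@]2(C)CCCC(C)(C)[C@H]12 | intermediate
19 | 6β-hydroxy-7α-(3-methylbutanoyloxy)labda-8,13E-dien-15-oic acid | O[C@@H]1[C@@H](OC(=O)CC(C)C)C(C)=C(CC/C(C)=C/C(=O)O)[C@@]2(C)CCCC(C)(C)[C@H]12 | intermediate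
20 | (5S,6S,7S,10S,13E)-6-acetoxy-7-(3-methylbutanoyloxy)labda-8,13-dien-15-oic acid | CC(=O)O[C@@H]1[C@@H](OC(=O)CC(C)C)C(C)=C(CC/C(C)=C/C(=O)O)[C@@]2(C)CCCC(C)(C)[C@H]12 | target

Total step count: 13. Longest linear sequence: 11 steps (4 to 20, steps 3–13).

**Steps most likely to fail**

Step 7. What may go wrong: loss of olefin-geometry control in the [2,3]-shift (allylic 1,2-strain with the C8 methyl favours the Z-olefin), which would invert the sense of chirality transfer and give the C9 epimer; competing lithiation at C9 is a second risk. The fallback builds the dienol by reagent control and sets out from 1, returning at 13. Geraniol is silylated (t-BuMe2SiCl, imidazole) to geranyl tert-butyldimethylsilyl ether F1. Oxidation at the E-methyl group (SeO2, t-BuOOH) gives the 8-hydroxy compound F2, and MsCl/LiCl gives the allylic chloride F3. Its allylbarium reagent (BaI2, lithium biphenylide, THF, −78 °C) should add to 1 at the unsubstituted allyl terminus with retention of the E-olefin to give the racemic dienol F4. Dess–Martin oxidation gives the dienone F5. CBS reduction ((R)-methyl oxazaborolidine, BH3·SMe2, cyclohexenyl as the large group) should give the (S)-dienol F6. KH/18-crown-6 (anionic oxy-Cope), protonation and Me2AlCl (ene closure) give the 15-O-silyl ether F7, and Bu4NF returns 13.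

Step 10. What may go wrong: deprotonation at the C8 methyl instead of C9 (exocyclic dienolate), oxygenation at the γ-carbon, and base-induced α-ketol transposition of the product. The fallback sets out from 15 and returns at 17. It traps the thermodynamic extended enol under non-basic equilibrating conditions and oxidises it electrophilically. Compound 15 with t-BuMe2SiOTf and Et3N (CH2Cl2, rt) should give the isolable 6-silyloxy-6,8-diene silyl ester F8. Rubottom oxidation with dimethyldioxirane from the α face, then mild desilylation (citric acid, MeOH), gives 17.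

Step 5. What may go wrong: slow substitution at the hindered allylic bromide, with elimination or allylic transposition of 3 and intramolecular oxa-Michael addition of the alkoxide to the enoate. The fallback is a reductive etherification that needs neither base nor bromide; it sets out from 1 and 6 and returns at 8. Silyl ether 6 (isolated in step 4 before methanolysis) and aldehyde 1 are treated with Et3SiH and catalytic Me3SiOTf (CH2Cl2, −78 °C), and 1,2-reduction of the intermediate oxocarbenium ion should give 8 directly.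

**Further compounds**

F1 | step 7 | geranyl tert-butyldimethylsilyl ether | CC(C)=CCC/C(C)=C/CO[Si](C)(C)C(C)(C)C
F2 | step 7 | (2E,6E)-8-(tert-butyldimethylsilyloxy)-2,6-dimethylocta-2,6-dien-1-ol | OC/C(C)=C/CC/C(C)=C/CO[Si](C)(C)C(C)(C)C
F3 | step 7 | tert-butyl{[(2E,6E)-8-chloro-3,7-dimethylocta-2,6-dien-1-yl]oxy}dimethylsilane | ClC/C(C)=C/CC/C(C)=C/CO[Si](C)(C)C(C)(C)C
F4 | step 7 | racemic (3E,7E)-9-(tert-butyldimethylsilyloxy)-3,7-dimethyl-1-(2,6,6-trimethylcyclohex-1-en-1-yl)nona-3,7-dien-1-ol | CC1=C(C(O)C/C(C)=C/CC/C(C)=C/CO[Si](C)(C)C(C)(C)C)C(C)(C)CCC1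
F5 | step 7 | (3E,7E)-9-(tert-butyldimethylsilyloxy)-3,7-dimethyl-1-(2,6,6-trimethylcyclohex-1-en-1-yl)nona-3,7-dien-1-one | CC1=C(C(=O)C/C(C)=C/CC/C(C)=C/CO[Si](C)(C)C(C)(C)C)C(C)(C)CCC1
F6 | step 7 | (1S,3E,7E)-9-(tert-butyldimethylsilyloxy)-3,7-dimethyl-1-(2,6,6-trimethylcyclohex-1-en-1-yl)nona-3,7-dien-1-ol | CC1=C([C@@H](O)C/C(C)=C/CC/C(C)=C/CO[Si](C)(C)C(C)(C)C)C(C)(C)CCC1
F7 | step 7 | 15-(tert-butyldimethylsilyloxy)labda-8(17),13E-dien-6β-ol | O[C@@H]1CC(=C)[C@H](CC/C(C)=C/CO[Si](C)(C)C(C)(C)C)[C@@]2(C)CCCC(C)(C)[C@H]12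
F8 | step 10 | tert-butyldimethylsilyl 6-(tert-butyldimethylsilyloxy)labda-6,8,13E-trien-15-oate | CC(C)(C)[Si](C)(C)OC1=CC(C)=C(CC/C(C)=C/C(=O)O[Si](C)(C)C(C)(C)C)[C@@]2(C)CCCC(C)(C)[C@H]12
F0 | step 5 | none | none
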